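**Retrosynthetic overview**
- The dihydropyranone, the only ring of the target, is closed last. An open-chain ethyl 3-silyloxy-5,7-dihydroxy ester undergoes one-pot δ-lactonisation, β-elimination of the C3 oxygen and acetal hydrolysis, copying the polyketide release (acyl transfer to the 5-OH, then loss of the β-hydroxyl). C3 needs no stereocontrol because both epimers converge.
- C5–C6 aldol disconnection: a 1,5-anti boron aldol joins a C6–C20 methyl ketone (syn-diol masked as an ethylidene dioxane) to racemic ethyl 3-(TBSO)-5-oxopentanoate (C1–C5). A 1,3-anti reduction then sets C7.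
- The methyl ketone comes from a hemiacetal/oxa-Michael addition (sets C4' syn to C6'), preceded by cross-metathesis with methyl vinyl ketone and enantioselective allylation of decan-1-ol (sets C6').
- The C1–C5 aldehyde comes from silylation and half-reduction of diethyl 3-hydroxyglutarate.
- Ring order: the temporary 1,3-dioxane forms first (step 3) and is removed in step 8; the dihydropyranone forms last (step 8).

Assumption: the SMILES is read as (6S)-6-[(2S,4S,6S)-2,4,6-trihydroxypentadecyl]-5,6-dihydro-2H-pyran-2-one (ring oxygen anti to the 2'-OH, triol all-syn). The silyloxy carbon of the C1–C5 aldehyde is used racemic on purpose, because it becomes sp2 in the last step.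

**Step 1**
Reactants: 1 decan-1-ol; 2 allyl acetate
Product: 4 (4S)-tridec-1-en-4-ol, via decanal 3 (not isolated)
Conditions: [Ir(cod)Cl]2 (2.5 mol %), (R)-Cl,MeO-BIPHEP (5 mol %), 4-chloro-3-nitrobenzoic acid (10 mol %), Cs2CO3 (20 mol %), 2 (3 equiv), THF, 100–110 °C (sealed tube)
Reagents that add atoms: none
Why: Krische iridium-catalysed transfer-hydrogenative carbonyl allylation: the cyclometallated π-allyl iridium complex dehydrogenates 1 to decanal 3 and returns the hydrogen after enantioselective allyl transfer to the Re face, which sets the S carbinol (C6' of the target; about 93–97% ee expected for a linear alkanol; the ligand antipode is the one I expect to give Re-face addition, to be confirmed by Mosher ester analysis).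

**Step 2**
Reactants: 4 (4S)-tridec-1-en-4-ol; 5 but-3-en-2-one
Product: 6 (3E,6S)-6-hydroxypentadec-3-en-2-one
Conditions: 5 (3 equiv), second-generation Grubbs catalyst [RuCl2(=CHPh)(PCy3)(H2IMes)] (3 mol %), CH2Cl2, 40 °C
Reagents that add atoms: none
Why: Olefin cross-metathesis between a terminal alkene and an electron-poor enone partner is selective for the E cross-product and leaves the free carbinol and its stereocentre untouched.

**Step 3**
Reactants: 6 (3E,6S)-6-hydroxypentadec-3-en-2-one; 7 acetaldehyde
Product: 9 1-[(2S,4S,6S)-2-methyl-6-nonyl-1,3-dioxan-4-yl]propan-2-one, via hemiacetal 8 (not isolated)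
Conditions: 7 (5 equiv), Bi(NO3)3·5H2O (10 mol %), CH2Cl2, rt
Reagents that add atoms: none
Why: Two-component hemiacetal/oxa-Michael (oxa-conjugate) addition: Bi(NO3)3 promotes reversible hemiacetal formation (8) and intramolecular conjugate addition through a chair with the nonyl, methyl and 2-oxopropyl groups all equatorial, so the new C–O bond (C4' of the target) is set syn to the existing carbinol under thermodynamic control (dr ≥ 15:1 expected).

**Step 4**
Reactants: 10 diethyl 3-hydroxypentanedioate
Product: 11 diethyl 3-[(tert-butyldimethylsilyl)oxy]pentanedioate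
Conditions: TBSCl (1.2 equiv), imidazole (2.5 equiv), DMF, rt
Reagents that add atoms: tert-butyldimethylsilyl chloride (TBSCl), CC(C)(C)[Si](C)(C)Cl
Why: Standard imidazole-promoted silylation of a secondary alcohol; the silyloxy group serves as protecting group now and as the leaving group for the final β-elimination.

**Step 5**
Reactants: 11 diethyl 3-[(tert-butyldimethylsilyl)oxy]pentanedioate
Product: 12 ethyl 3-[(tert-butyldimethylsilyl)oxy]-5-oxopentanoate (racemic)
Conditions: i-Bu2AlH (1.05 equiv), CH2Cl2, −78 °C; then MeOH, aq. potassium sodium tartrate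
Reagents that add atoms: none
Why: Partial ester reduction with one equivalent of i-Bu2AlH at −78 °C stops at the tetrahedral aluminium hemiacetal, which gives the aldehyde on work-up; the two esters are equivalent, so the mono-aldehyde forms statistically (recovered 11 is recycled) and is racemic, which does not matter because this carbon becomes sp2 in step 8.

**Step 6**
Reactants: 9 1-[(2S,4S,6S)-2-methyl-6-nonyl-1,3-dioxan-4-yl]propan-2-one; 12 ethyl 3-[(tert-butyldimethylsilyl)oxy]-5-oxopentanoate
Product: 14 ethyl (5S)-3-[(tert-butyldimethylsilyl)oxy]-5-hydroxy-8-[(2S,4S,6S)-2-methyl-6-nonyl-1,3-dioxan-4-yl]-7-oxooctanoate (1:1 at C3), via dibutylboron enolate 13 (not isolated)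
Conditions: 9, Bu2BOTf (1.2 equiv), i-Pr2NEt (1.5 equiv), Et2O, −78 °C; then 12 (1.3 equiv), −78 → −30 °C; then MeOH, pH 7 buffer, 30% H2O2, 0 °C
Reagents that add atoms: none
Why: Boron-mediated aldol of a β-alkoxy methyl ketone with 1,5-anti induction (Paterson/Evans): kinetic enolisation on the methyl side gives 13, and the β dioxane oxygen biases the boat-like transition state so that the new C5 carbinol (the future ring C6) forms anti to it (5S, dr ≥ 10:1 expected), while the remote racemic silyloxy centre of 12 has little influence.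

**Step 7**
Reactants: 14 ethyl (5S)-3-[(tert-butyldimethylsilyl)oxy]-5-hydroxy-8-[(2S,4S,6S)-2-methyl-6-nonyl-1,3-dioxan-4-yl]-7-oxooctanoate
Product: 15 ethyl (5R,7R)-3-[(tert-butyldimethylsilyl)oxy]-5,7-dihydroxy-8-[(2S,4R,6S)-2-methyl-6-nonyl-1,3-dioxan-4-yl]octanoate (1:1 at C3)
Conditions: Me4NBH(OAc)3 (5 equiv), MeCN/AcOH (1:1), −30 °C
Reagents that add atoms: none
Why: Evans–Saksena hydroxyl-directed reduction: the C5 hydroxyl binds the triacetoxyborohydride and delivers hydride intramolecularly through a chair-like transition state, giving the 1,3-anti diol (new C7 carbinol, the future C2'), which is at the same time syn to the dioxane oxygen as the target requires (the descriptors at C5 and dioxane C4 change only because CIP priorities change).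

**Step 8**
Reactants: 15 ethyl (5R,7R)-3-[(tert-butyldimethylsilyl)oxy]-5,7-dihydroxy-8-[(2S,4R,6S)-2-methyl-6-nonyl-1,3-dioxan-4-yl]octanoate
Product: 18 (6S)-6-[(2S,4S,6S)-2,4,6-trihydroxypentadecyl]-5,6-dihydro-2H-pyran-2-one (target), via silyloxy lactone 16 (not isolated), via dioxane-protected pyranone 17 (not isolated)
Conditions: PPTS (20 mol %), PhMe, 70 °C (EtOH swept out); then DBU (2 equiv), rt; then 2 M aq. HCl, THF, 40 °C
Reagents that add atoms: none
Why: Thioesterase/dehydratase-like release cascade built from three known reaction types: acid-catalysed δ-lactonisation of the 5-hydroxy ester (the 7-OH could only give an eight-membered ring), E1cB β-elimination of silanolate from lactone 16 that funnels both C4 epimers into one alkene, and acid hydrolysis of the ethylidene acetal of 17; no stereocentre is formed or touched, and the 6,2'-anti relationship keeps the free 2'-OH from oxa-Michael closure because the bicyclic adduct would need an endo side chain.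

**Compound list**
1 | decan-1-ol | CCCCCCCCCCO | starting material
2 | allyl acetate (prop-2-en-1-yl acetate) | C=CCOC(C)=O | starting material
3 | decanal | CCCCCCCCCC=O | intermediate
4 | (4S)-tridec-1-en-4-ol | CCCCCCCCC[C@H](O)CC=C | intermediate
5 | but-3-en-2-one (methyl vinyl ketone) | CC(=O)C=C | starting material
6 | (3E,6S)-6-hydroxypentadec-3-en-2-one | CCCCCCCCC[C@H](O)C/C=C/C(C)=O | intermediate
7 | acetaldehyde | CC=O | starting material
8 | (3E,6S)-6-(1-hydroxyethoxy)pentadec-3-en-2-one (hemiacetal; hemiacetal carbon either configuration) | CCCCCCCCC[C@H](OC(C)O)C/C=C/C(C)=O | intermediate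
9 | 1-[(2S,4S,6S)-2-methyl-6-nonyl-1,3-dioxan-4-yl]propan-2-one (all-cis dioxane) | CCCCCCCCC[C@H]1C[C@@H](CC(C)=O)O[C@@H](C)O1 | intermediate
10 | diethyl 3-hydroxypentanedioate | CCOC(=O)CC(O)CC(=O)OCC | starting material
11 | diethyl 3-[(tert-butyldimethylsilyl)oxy]pentanedioate | CCOC(=O)CC(O[Si](C)(C)C(C)(C)C)CC(=O)OCC | intermediate
12 | ethyl 3-[(tert-butyldimethylsilyl)oxy]-5-oxopentanoate (racemic) | CCOC(=O)CC(O[Si](C)(C)C(C)(C)C)CC=O | intermediate
13 | dibutyl({3-[(2S,4S,6S)-2-methyl-6-nonyl-1,3-dioxan-4-yl]prop-1-en-2-yl}oxy)borane (boron enolate of 9) | CCCCCCCCC[C@H]1C[C@@H](CC(=C)OB(CCCC)CCCC)O[C@@H](C)O1 | intermediate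
14 | ethyl (5S)-3-[(tert-butyldimethylsilyl)oxy]-5-hydroxy-8-[(2S,4S,6S)-2-methyl-6-nonyl-1,3-dioxan-4-yl]-7-oxooctanoate (1:1 at C3) | CCCCCCCCC[C@H]1C[C@@H](CC(=O)C[C@@H](O)CC(O[Si](C)(C)C(C)(C)C)CC(=O)OCC)O[C@@H](C)O1 | intermediate
15 | ethyl (5R,7R)-3-[(tert-butyldimethylsilyl)oxy]-5,7-dihydroxy-8-[(2S,4R,6S)-2-methyl-6-nonyl-1,3-dioxan-4-yl]octanoate (1:1 at C3) | CCCCCCCCC[C@H]1C[C@@H](C[C@H](O)C[C@@H](O)CC(O[Si](C)(C)C(C)(C)C)CC(=O)OCC)O[C@@H](C)O1 | intermediate
16 | (6R)-4-[(tert-butyldimethylsilyl)oxy]-6-{(2S)-2-hydroxy-3-[(2S,4R,6S)-2-methyl-6-nonyl-1,3-dioxan-4-yl]propyl}oxan-2-one (1:1 at C4) | CCCCCCCCC[C@H]1C[C@@H](C[C@H](O)C[C@@H]2CC(O[Si](C)(C)C(C)(C)C)CC(=O)O2)O[C@@H](C)O1 | intermediate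
17 | (6S)-6-{(2S)-2-hydroxy-3-[(2S,4R,6S)-2-methyl-6-nonyl-1,3-dioxan-4-yl]propyl}-5,6-dihydro-2H-pyran-2-one | CCCCCCCCC[C@H]1C[C@@H](C[C@H](O)C[C@@H]2CC=CC(=O)O2)O[C@@H](C)O1 | intermediate
18 | (6S)-6-[(2S,4S,6S)-2,4,6-trihydroxypentadecyl]-5,6-dihydro-2H-pyran-2-one | CCCCCCCCC[C@H](O)C[C@H](O)C[C@H](O)C[C@@H]1CC=CC(=O)O1 | target

**Step count**
Total: 8 steps. Longest linear sequence: 6 steps (steps 1, 2, 3, 6, 7, 8); steps 4 and 5 make the C1–C5 aldehyde in parallel.

**Steps most likely to fail, with fallbacks**

Step 8 (ring-closing cascade). Loss of silanolate from 16 may be slow, the acetal may migrate onto the 5,7-diol under the acid used for ring closure, or partial desilylation may leave a β-hydroxy lactone that DBU does not dehydrate. The fallback sets out from 15 and changes how the C3 oxygen leaves. Aqueous HCl/THF strips the silyl ether and the acetal and closes the ring to (4RS,6R)-4-hydroxy-6-[(2S,4S,6S)-2,4,6-trihydroxypentadecyl]oxan-2-one F1. Ac2O/pyridine/DMAP converts it into its tetra-O-acetate F2, in which only the acetoxy group β to the lactone carbonyl can leave by E1cB when DBU is added, giving the 2',4',6'-tri-O-acetate of the target F3. Acid-catalysed methanolysis (AcCl in MeOH, 0 °C → rt, then concentration to re-close any opened hydroxy ester) removes the acetates and comes back to the route at 18.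

Step 5 (half-reduction of a symmetric diester). The reduction is statistical and can over-reduce to the dialdehyde or the alcohol. The fallback sets out from 11 and differentiates the two esters by hydrolysis instead of hydride. Monohydrolysis with one equivalent of aq. NaOH in THF at 0 °C gives 3-[(tert-butyldimethylsilyl)oxy]-5-ethoxy-5-oxopentanoic acid F4. BH3·SMe2 reduces only the carboxylic acid to ethyl 3-[(tert-butyldimethylsilyl)oxy]-5-hydroxypentanoate F5, which is oxidised at once (Swern: (COCl)2, DMSO, Et3N) and comes back to the route at 12.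

Step 3 (bismuth-mediated hemiacetal/oxa-Michael addition). The two-component addition to a methyl enone may stall at the hemiacetal or lose diastereoselectivity by retro-Michael opening. The fallback sets out from 6 and tethers the oxygen nucleophile through boron instead of a hemiacetal. PhB(OH)2 with a tertiary-amine/thiourea catalyst gives, by intramolecular oxa-Michael addition of the boronic hemiester, the cis cyclic boronate 1-[(4S,6S)-6-nonyl-2-phenyl-1,3,2-dioxaborinan-4-yl]propan-2-one F6. H2O2/aq. NaHCO3 releases (4S,6S)-4,6-dihydroxypentadecan-2-one F7, and thermodynamic acetalisation with 1,1-diethoxyethane/PPTS (all-equatorial dioxane) comes back to the route at 9.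

**Further compounds**
F1 | step 8 | (4RS,6R)-4-hydroxy-6-[(2S,4S,6S)-2,4,6-trihydroxypentadecyl]oxan-2-one | CCCCCCCCC[C@H](O)C[C@H](O)C[C@H](O)C[C@@H]1CC(O)CC(=O)O1
F2 | step 8 | tetra-O-acetate of F1 (all four hydroxyls acetylated, configurations unchanged) | CCCCCCCCC[C@H](OC(C)=O)C[C@H](OC(C)=O)C[C@H](OC(C)=O)C[C@@H]1CC(OC(C)=O)CC(=O)O1
F3 | step 8 | 2',4',6'-tri-O-acetate of target 18 | CCCCCCCCC[C@H](OC(C)=O)C[C@H](OC(C)=O)C[C@H](OC(C)=O)C[C@@H]1CC=CC(=O)O1
F4 | step 5 | 3-[(tert-butyldimethylsilyl)oxy]-5-ethoxy-5-oxopentanoic acid (racemic) | CCOC(=O)CC(O[Si](C)(C)C(C)(C)C)CC(=O)O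
F5 | step 5 | ethyl 3-[(tert-butyldimethylsilyl)oxy]-5-hydroxypentanoate (racemic) | CCOC(=O)CC(O[Si](C)(C)C(C)(C)C)CCO
F6 | step 3 | 1-[(4S,6S)-6-nonyl-2-phenyl-1,3,2-dioxaborinan-4-yl]propan-2-one | CCCCCCCCC[C@H]1C[C@@H](CC(C)=O)OB(c2ccccc2)O1
F7 | step 3 | (4S,6S)-4,6-dihydroxypentadecan-2-one | CCCCCCCCC[C@H](O)C[C@H](O)CC(C)=O
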